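The readings are calculated for an exercise; scatter was added.

**The decision.** I had to decide whether the next flask could be charged at c(substrate) = 0.20 M, between the two earlier charges, and left for 2.5 d with just three samples.

| flask | substrate | remark | time |
|---|---|---|---|
| Sunday's | 0.13 M | run made earlier |  |
| Wednesday's | 0.30 M | run made earlier |  |
| flask | 0.20 M |  | 2.5 d |

| run | time / h | isomer of the product / % | target / % | substrate / % |
|---|---|---|---|---|
| Sunday's | 3.00 | 9 | 20 | 46 |
| Sunday's | 4.00 | 13 | 25 | 34 |
| Sunday's | 6.00 | 16 | 32 | 25 |
| Sunday's | 10.0 | 19 | 36 | 15 |
| Sunday's | 15.0 | 19 | 43 | 10 |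
| Sunday's | 25.0 | 19 | 43 | 7 |
| Sunday's | 40.0 | 25 | 44 | 7 |
| Wednesday's | 2.00 | 9 | 13 | 59 |
| Wednesday's | 6.00 | 15 | 30 | 25 |
| Wednesday's | 10.0 | 18 | 36 | 15 |
| Wednesday's | 15.0 | 21 | 38 | 9 |
| Wednesday's | 20.0 | 23 | 40 | 3 |
| Wednesday's | 30.0 | 19 | 46 | 7 |
| Wednesday's | 40.0 | 23 | 45 | 2 |

(scatter of a reading: 2 percentage points)

* share of isomer of the product in isomer of the product plus target at 10 min
* share of isomer of the product in isomer of the product plus target at 3.0 h
* share of isomer of the product in isomer of the product plus target at 2.5 d
* which of isomer of the product and target there is more of at 2.5 d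

- a reading or a percentage of target counts all its forms, free or not
- a reading of substrate is of its free form alone

**The isomer split.** That decision hung on one quantity. Pooling the two last readings, at 40.0 h, I got 35.0 % for the isomer split (the selectivity), meaning isomer of the product over isomer of the product plus target. The same pooling of the first readings of the two runs gave 35.3 %, so the readings showed no drift with time. At 10.0 h, Sunday's run read 34.5 % and Wednesday's 33.3 %, so the charge moved it little. I therefore committed to the split at all three asked times. Because the split lies below one half, I expected target to lead. The time of 10 min lies outside the readings, so that value was the least secure. I kept the charge and the plan.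

**The forecast.** It gave 34 %, 34 % and 34 %, with target ahead, saying “There is no visible drift”. That is 1 percentage point below my split.

**The result.** The flask gave 32.4 %, 32.3 % and 35.3 %, with target at 44.5 % against 24.3 % of isomer of the product, so the forecast stands. The relaxation half-life of substrate and isomer of the product by their step alone, both ways together, is 0.543 d, short against 2.5 d. My split lay 0.30 points from the flask's end value.

    substrate ⇌ third isomer (K = 0.380, k = 0.0370 /h)
    substrate ⇌ target (K = 7.20, k = 0.100 /h)
    target → over-reaction product (k = 0.00470 /h)
    substrate + target ⇌ idle adduct, settled at all times (K = 120 /M)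
    substrate ⇌ isomer of the product (K = 9.30, k = 0.0480 /h)

**A thinner flask.** Charged at 0.050 M, the neighbour should by the split have stood at 35.0 %, with target ahead. It gave 32.4 %, 32.4 % and then 39.6 % at 2.5 d, which is 4.6 points above the split, with target still ahead at 44.9 % against 29.4 %. A late rise of that kind in this flask is what would have made the forecast wrong.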